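**Retrosynthetic overview**

1. The last operation is acid removal of the aryl MOM ether, the C5 silyl ether and the 6,7-acetonide from the fully protected tetrahydrochromone.
2. Key disconnection C8–C8a: C8, the only chlorinated carbon, lies between the C7 stereocentre and C8a, the electrophilic β-carbon of the pyranone enone (C4=O, C4a=C8a). A planar α-chloro radical at C8 can therefore close the carbocycle C4a–C5–C6–C7–C8–C8a from either C8 epimer, ipso to a sulfonyl group that then leaves; this ring is formed last.
3. The α-chloro acid at C8 comes from the C8 aldehyde by trichloromethyl addition and Jocic reaction; N-acyloxyphthalimide formation and S-oxidation complete the radical precursor.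
4. Disconnection C4a–C5: a 3-magnesiated 2-(methylsulfanyl)pyranone adds to a D-erythrose aldehyde (C5–C8, from 2,3-O-isopropylidene-D-erythronolactone); Felkin–Anh addition sets C5.
5. The pyranone ring is formed first, from a 3-arylpropanoate and a ketene dithioacetal (Claisen condensation, cyclisation), and is then iodinated at C3.

Key step: step 15

Remark: chain atoms carry the target's chromone locants (pyranone C3 = C4a, pyranone C2 = C8a). The sulfone is a methyl sulfone (the S-substituent leaves with the sulfinate, and the methylsulfanyl pyranone comes from commercial 3), and the phenol is a MOM ether because steps 8 and 12 are strongly basic. Compounds 1, 3, 8 and 21 are assumed commercial.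

**Route**

Step 1
Reactants: 1 3-(3-hydroxy-4-methoxyphenyl)propanoic acid
Product: 2 methyl 3-(3-hydroxy-4-methoxyphenyl)propanoate
Conditions: MeOH, H2SO4 (cat.), reflux
Reagents that add atoms: methanol, CO
Why: Fischer esterification; the phenol does not react under acid catalysis.

Step 2
Reactants: 2 methyl 3-(3-hydroxy-4-methoxyphenyl)propanoate; 3 4,4-bis(methylsulfanyl)but-3-en-2-one
Product: 5 6-[2-(3-hydroxy-4-methoxyphenyl)ethyl]-2-(methylsulfanyl)-4H-pyran-4-one, via diketone 4 (not isolated)
Conditions: NaH (3.5 equiv), THF, 0 → 50 °C; AcOH; then TFA, CH2Cl2, rt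
Reagents that add atoms: none
Why: Crossed Claisen condensation of the methyl ketone enolate of 3 with ester 2 (the phenoxide is a spectator) gives the 1,3-diketone, whose enol oxygen then adds 6-endo to the protonated ketene dithioacetal carbon and loses methanethiol (addition–elimination), the closure known for 2-hydroxyaryl α-oxo ketene dithioacetals going to 2-(methylsulfanyl)chromones.

Step 3
Reactants: 5 6-[2-(3-hydroxy-4-methoxyphenyl)ethyl]-2-(methylsulfanyl)-4H-pyran-4-one
Product: 6 6-{2-[4-methoxy-3-(methoxymethoxy)phenyl]ethyl}-2-(methylsulfanyl)-4H-pyran-4-one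
Conditions: MOMCl, i-Pr2NEt, CH2Cl2, 0 °C → rt
Reagents that add atoms: chloromethyl methyl ether, COCCl
Why: O-alkylation of the phenol (methoxymethyl ether formation); the MOM ether is stable to the organomagnesium, hydroxide and peracid steps ahead and falls in the final acid step.

Step 4
Reactants: 6 6-{2-[4-methoxy-3-(methoxymethoxy)phenyl]ethyl}-2-(methylsulfanyl)-4H-pyran-4-one
Product: 7 3-iodo-6-{2-[4-methoxy-3-(methoxymethoxy)phenyl]ethyl}-2-(methylsulfanyl)-4H-pyran-4-one
Conditions: NIS, MeCN, 0 °C → rt, dark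
Reagents that add atoms: N-iodosuccinimide, O=C1CCC(=O)N1I
Why: Electrophilic iodination at C3, the α-carbon of the push–pull ketene O,S-acetal unit and the most nucleophilic carbon; C5 and the dialkoxyarene should not react with NIS in the absence of acid.

Step 5
Reactants: 8 2,3-O-isopropylidene-D-erythronolactone
Product: 9 (4R,5R)-5-(hydroxymethyl)-N-methoxy-N,2,2-trimethyl-1,3-dioxolane-4-carboxamide
Conditions: MeNH(OMe)·HCl, i-PrMgCl, THF, −20 → 0 °C
Reagents that add atoms: N,O-dimethylhydroxylamine hydrochloride, CNOC.Cl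
Why: Aminolysis of the lactone by the chloromagnesium amide (Weinreb amide formation); the two sugar stereocentres are not touched.

Step 6
Reactants: 9 (4R,5R)-5-(hydroxymethyl)-N-methoxy-N,2,2-trimethyl-1,3-dioxolane-4-carboxamide
Product: 10 (4R,5R)-N-methoxy-N,2,2-trimethyl-5-[(triethylsilyloxy)methyl]-1,3-dioxolane-4-carboxamide
Conditions: TESCl, imidazole, CH2Cl2, 0 °C
Reagents that add atoms: chlorotriethylsilane, CC[Si](CC)(CC)Cl
Why: Silylation of the primary alcohol; it stops relactonisation, and a primary triethylsilyl ether can later be oxidised directly to the aldehyde.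

Step 7
Reactants: 10 (4R,5R)-N-methoxy-N,2,2-trimethyl-5-[(triethylsilyloxy)methyl]-1,3-dioxolane-4-carboxamide
Product: 11 2,3-O-isopropylidene-4-O-triethylsilyl-D-erythrose [(4R,5R)-2,2-dimethyl-5-[(triethylsilyloxy)methyl]-1,3-dioxolane-4-carbaldehyde]
Conditions: DIBAL-H, THF, −78 °C; Rochelle salt
Reagents that add atoms: none
Why: Hydride reduction of the Weinreb amide stops at the chelated hemiaminal, which gives the aldehyde on work-up; the cis-dioxolane aldehyde is used crude so that C2 does not epimerise.

Step 8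
Reactants: 7 3-iodo-6-{2-[4-methoxy-3-(methoxymethoxy)phenyl]ethyl}-2-(methylsulfanyl)-4H-pyran-4-one; 11 2,3-O-isopropylidene-4-O-triethylsilyl-D-erythrose
Product: 13 (5S)-alcohol 3-[(S)-hydroxy{(4S,5R)-2,2-dimethyl-5-[(triethylsilyloxy)methyl]-1,3-dioxolan-4-yl}methyl]-6-{2-[4-methoxy-3-(methoxymethoxy)phenyl]ethyl}-2-(methylsulfanyl)-4H-pyran-4-one, via pyranonylmagnesium chloride 12 (not isolated)
Conditions: i-PrMgCl·LiCl (1.1 equiv), THF, −60 °C; then 11 (1.3 equiv), −78 → −40 °C; aq. NH4Cl
Reagents that add atoms: none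
Why: Iodine–magnesium exchange (turbo-Grignard) followed by Grignard addition to the aldehyde forms C4a–C5; C5 is set by Felkin–Anh addition (dioxolane C6–O bond anti to the nucleophile), which should favour the 5,6-anti (5S) alcohol, the C5 epimer being removed by chromatography.

Step 9
Reactants: 13 (5S)-alcohol
Product: 14 5-O-tert-butyldimethylsilyl ether of 13 (5S; C6 and C7 as in 11; C8 still CH2OSiEt3)
Conditions: TBSOTf, 2,6-lutidine, CH2Cl2, −78 → −20 °C
Reagents that add atoms: tert-butyldimethylsilyl triflate, CC(C)(C)[Si](C)(C)OS(=O)(=O)C(F)(F)F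
Why: Silyl ether formation on the hindered secondary alcohol with the silyl triflate; the triethylsilyl ether, acetonide and MOM ether should survive these conditions at low temperature.

Step 10
Reactants: 14 5-O-TBS 8-O-triethylsilyl ether
Product: 15 C8 aldehyde (14 with CHO in place of CH2OSiEt3; 5S, cis-dioxolane unchanged)
Conditions: (COCl)2, DMSO, CH2Cl2, −78 → −35 °C; Et3N, −78 → 0 °C
Reagents that add atoms: none
Why: Swern oxidation with in situ cleavage of the primary triethylsilyl ether, a known selectivity over secondary TBS ethers, gives the aldehyde without a separate deprotection; the thioether is inert to activated DMSO at low temperature.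

Step 11
Reactants: 15 C8 aldehyde
Product: 16 trimethylsilyl ether of the trichloromethyl carbinol (C8 carries OSiMe3 and CCl3; both C8 epimers)
Conditions: Me3SiCCl3, n-Bu4NOAc (10 mol%), THF, −20 → 0 °C
Reagents that add atoms: trimethyl(trichloromethyl)silane, C[Si](C)(C)C(Cl)(Cl)Cl
Why: Acetate-catalysed nucleophilic trichloromethylation of the aldehyde under nearly neutral conditions, which protects C7 from epimerisation; the new C8 centre forms as a mixture, which does not matter because C8 becomes a planar radical in step 15.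

Step 12
Reactants: 16 trimethylsilyl ether of the trichloromethyl carbinol
Product: 20 2-chloro acid (chain CH(OTBS)–CH(O)–CH(O)–CHCl–CO2H on pyranone C3 with O6/O7 as acetonide; 5S; both C8 epimers), via trichloromethyl carbinol 17 (not isolated), via gem-dichloroepoxide 18 (not isolated), via 2-chloroacyl chloride 19 (not isolated)
Conditions: KOH, LiCl (excess), DME/H2O, 0 °C → rt; then aq. citric acid to pH 3–4
Reagents that add atoms: potassium hydroxide, [K+].[OH-]; lithium chloride, [Li+].[Cl-]
Why: Jocic reaction: hydroxide removes the trimethylsilyl group, the alkoxide closes to the gem-dichloroepoxide, chloride (kept in large excess) opens it at C8 by SN2 to the acyl chloride, and hydrolysis gives the α-chloro acid.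

Step 13
Reactants: 20 2-chloro acid; 21 N-hydroxyphthalimide
Product: 22 N-acyloxyphthalimide of 20 (C8 epimers)
Conditions: DIC, CH2Cl2, 0 °C → rt
Reagents that add atoms: none
Why: Carbodiimide esterification gives the redox-active ester; DMAP is left out so that the α-chloro acid does not form a ketene.

Step 14
Reactants: 22 N-acyloxyphthalimide
Product: 23 sulfone of 22: 2-(methylsulfonyl)pyranone carrying the 2-chloro N-acyloxyphthalimide chain (key-step precursor; C8 epimers)
Conditions: mCPBA (2.5 equiv), CH2Cl2, 0 °C → rt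
Reagents that add atoms: 3-chloroperbenzoic acid, OOC(=O)c1cccc(Cl)c1
Why: Peracid oxidation of the sulfide to the sulfone; the electron-poor pyranone double bonds and the activated ester are inert to mCPBA, and the electrophilic sulfone is made last so that it meets no nucleophile.

Step 15
Reactants: 23 sulfone N-acyloxyphthalimide
Product: 24 (5S,6R,7S,8R)-5-(tert-butyldimethylsilyloxy)-8-chloro-6,7-(isopropylidenedioxy)-2-{2-[4-methoxy-3-(methoxymethoxy)phenyl]ethyl}-5,6,7,8-tetrahydro-4H-chromen-4-one (C5–C8 arranged as in the target)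
Conditions: Ru(bpy)3(PF6)2 (2 mol%), Hantzsch ester (1.5 equiv, added over 8 h), i-Pr2NEt·HBF4 (1 equiv), degassed CH2Cl2 (5 mM), blue LEDs, rt
Reagents that add atoms: none
Why: Proposed new method: Ru(I), formed by reductive quenching of excited Ru(bpy)3(2+) by the Hantzsch ester, transfers one electron to the phthalimide ester, which loses phthalimide anion and CO2 to give the α-chloroalkyl radical at C8 (planar, so both C8 epimers of 23 converge); this radical adds to C8a, the enone β-carbon ipso to the sulfonyl group, and the C4a radical so formed (stabilised by the C4 carbonyl) expels MeSO2• by β-scission, restoring the pyranone. The closest known reaction types are reductive decarboxylative radical generation from N-acyloxyphthalimides (used for Giese additions and for alkenylation with vinyl sulfones) and intramolecular radical ipso-substitution of heteroaryl sulfones; their combination on a 2-sulfonyl-4-pyranone with an α-chloro radical is not established. The carbocycle C4a–C5–C6–C7–C8–C8a closes in 6-endo-trig mode, which should be favoured over 5-exo attack at C4a because the tether sits on the α-carbon of the enone and because only the 6-endo adduct can lose the sulfonyl radical irreversibly. The new stereocentre C8 is under substrate control: a chair-like transition state with chlorine pseudo-equatorial and anti to the C7–O bond, on the face away from the cis-fused dioxolane, should give the 7,8-trans (8R) chloride, but this preference is a prediction and not an established result. The step needs ring closure to outrun hydrogen transfer to the C8 radical, which high dilution and slow addition of the Hantzsch ester should secure, and it needs the chlorine to survive, which the mild reductant (about −1.3 V) and the low tendency of an α-chloro radical to be oxidised or reduced should secure.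

Step 16
Reactants: 24 fully protected tetrahydrochromone
Product: 25 (5S,6S,7S,8R)-8-chloro-5,6,7-trihydroxy-2-[2-(3-hydroxy-4-methoxyphenyl)ethyl]-5,6,7,8-tetrahydro-4H-chromen-4-one (CNP0362174.1)
Conditions: TFA/H2O (4:1), 0 °C → rt
Reagents that add atoms: none
Why: Acid hydrolysis removes the acetonide, the silyl ether and the MOM acetal in one operation; no base is used, because the trans-7-hydroxy-8-chloride would close to the epoxide.

**Compound list**

1 | 3-(3-hydroxy-4-methoxyphenyl)propanoic acid | COc1ccc(CCC(=O)O)cc1O | starting material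
2 | methyl 3-(3-hydroxy-4-methoxyphenyl)propanoate | COc1ccc(CCC(=O)OC)cc1O | intermediate
3 | 4,4-bis(methylsulfanyl)but-3-en-2-one | CC(=O)C=C(SC)SC | starting material
4 | 7-(3-hydroxy-4-methoxyphenyl)-1,1-bis(methylsulfanyl)hept-1-ene-3,5-dione | COc1ccc(CCC(=O)CC(=O)C=C(SC)SC)cc1O | intermediate
5 | 6-[2-(3-hydroxy-4-methoxyphenyl)ethyl]-2-(methylsulfanyl)-4H-pyran-4-one | COc1ccc(CCc2cc(=O)cc(SC)o2)cc1O | intermediate
6 | 6-{2-[4-methoxy-3-(methoxymethoxy)phenyl]ethyl}-2-(methylsulfanyl)-4H-pyran-4-one | COCOc1cc(CCc2cc(=O)cc(SC)o2)ccc1OC | intermediate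
7 | 3-iodo-6-{2-[4-methoxy-3-(methoxymethoxy)phenyl]ethyl}-2-(methylsulfanyl)-4H-pyran-4-one | COCOc1cc(CCc2cc(=O)c(I)c(SC)o2)ccc1OC | intermediate
8 | 2,3-O-isopropylidene-D-erythronolactone, (3aR,6aR) | CC1(C)O[C@@H]2COC(=O)[C@@H]2O1 | starting material
9 | (4R,5R)-5-(hydroxymethyl)-N-methoxy-N,2,2-trimethyl-1,3-dioxolane-4-carboxamide | CON(C)C(=O)[C@H](OC1(C)C)[C@H](O1)CO | intermediate
10 | (4R,5R)-N-methoxy-N,2,2-trimethyl-5-[(triethylsilyloxy)methyl]-1,3-dioxolane-4-carboxamide | CON(C)C(=O)[C@H](OC1(C)C)[C@H](O1)CO[Si](CC)(CC)CC | intermediate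
11 | 2,3-O-isopropylidene-4-O-triethylsilyl-D-erythrose | O=C[C@H](OC1(C)C)[C@H](O1)CO[Si](CC)(CC)CC | intermediate
12 | [6-{2-[4-methoxy-3-(methoxymethoxy)phenyl]ethyl}-2-(methylsulfanyl)-4-oxo-4H-pyran-3-yl]magnesium chloride (LiCl complex) | COCOc1cc(CCc2cc(=O)c([Mg]Cl)c(SC)o2)ccc1OC | intermediate
13 | (5S)-alcohol from 12 and 11 (full name in step 8) | COCOc1cc(CCc2cc(=O)c([C@H](O)[C@H](OC3(C)C)[C@H](O3)CO[Si](CC)(CC)CC)c(SC)o2)ccc1OC | intermediate
14 | 5-O-tert-butyldimethylsilyl ether of 13 | COCOc1cc(CCc2cc(=O)c([C@H](O[Si](C)(C)C(C)(C)C)[C@H](OC3(C)C)[C@H](O3)CO[Si](CC)(CC)CC)c(SC)o2)ccc1OC | intermediate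
15 | C8 aldehyde | COCOc1cc(CCc2cc(=O)c([C@H](O[Si](C)(C)C(C)(C)C)[C@H](OC3(C)C)[C@H](O3)C=O)c(SC)o2)ccc1OC | intermediate
16 | trimethylsilyl ether of the trichloromethyl carbinol (C8 epimers) | COCOc1cc(CCc2cc(=O)c([C@H](O[Si](C)(C)C(C)(C)C)[C@H](OC3(C)C)[C@H](O3)C(O[Si](C)(C)C)C(Cl)(Cl)Cl)c(SC)o2)ccc1OC | intermediate
17 | trichloromethyl carbinol (C8 epimers) | COCOc1cc(CCc2cc(=O)c([C@H](O[Si](C)(C)C(C)(C)C)[C@H](OC3(C)C)[C@H](O3)C(O)C(Cl)(Cl)Cl)c(SC)o2)ccc1OC | intermediate
18 | gem-dichloroepoxide | COCOc1cc(CCc2cc(=O)c([C@H](O[Si](C)(C)C(C)(C)C)[C@H](OC3(C)C)[C@H](O3)C4OC4(Cl)Cl)c(SC)o2)ccc1OC | intermediate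
19 | 2-chloroacyl chloride | COCOc1cc(CCc2cc(=O)c([C@H](O[Si](C)(C)C(C)(C)C)[C@H](OC3(C)C)[C@H](O3)C(Cl)C(=O)Cl)c(SC)o2)ccc1OC | intermediate
20 | 2-chloro acid (C8 epimers) | COCOc1cc(CCc2cc(=O)c([C@H](O[Si](C)(C)C(C)(C)C)[C@H](OC3(C)C)[C@H](O3)C(Cl)C(=O)O)c(SC)o2)ccc1OC | intermediate
21 | N-hydroxyphthalimide | O=C1N(O)C(=O)c2ccccc12 | starting material
22 | N-acyloxyphthalimide of 20 | COCOc1cc(CCc2cc(=O)c([C@H](O[Si](C)(C)C(C)(C)C)[C@H](OC3(C)C)[C@H](O3)C(Cl)C(=O)ON4C(=O)c5ccccc5C4=O)c(SC)o2)ccc1OC | intermediate
23 | 2-(methylsulfonyl)pyranone N-acyloxyphthalimide (key-step precursor) | COCOc1cc(CCc2cc(=O)c([C@H](O[Si](C)(C)C(C)(C)C)[C@H](OC3(C)C)[C@H](O3)C(Cl)C(=O)ON4C(=O)c5ccccc5C4=O)c(S(C)(=O)=O)o2)ccc1OC | intermediate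
24 | fully protected target (5-O-TBS, 6,7-acetonide, aryl MOM ether) | COCOc1cc(CCc2cc(=O)c3c(o2)[C@H](Cl)[C@@H](OC4(C)C)[C@@H](O4)[C@H]3O[Si](C)(C)C(C)(C)C)ccc1OC | intermediate
25 | (5S,6S,7S,8R)-8-chloro-5,6,7-trihydroxy-2-[2-(3-hydroxy-4-methoxyphenyl)ethyl]-5,6,7,8-tetrahydro-4H-chromen-4-one | COc1ccc(CCc2cc(=O)c3c(o2)[C@H](Cl)[C@@H](O)[C@@H](O)[C@H]3O)cc1O | target

**Step count**

Total: 16 steps. Longest linear sequence: 13 steps (steps 1–4, then 8–16); the aldehyde arm (steps 5–7) has 3 steps.

**Steps most likely to fail**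

1. Step 15 (Proposed new method). Hydrogen transfer to the C8 radical, or reversible 5-exo attack at C4a, may outrun the 6-endo attack on the hindered, sulfonyl-bearing carbon, so that the radical is reduced without ring closure. The fallback uses known reactions only, sets out from acid 20 and returns at 24. Oxidation of 20 with mCPBA gives the sulfone acid F1. NaBH4 (THF/EtOH, −20 °C) replaces the sulfonyl group by hydrogen through hydride addition–elimination, as in the desulfonylation of 2-sulfonyl azines, and gives the C8a-unsubstituted pyranone acid F2. DIC and 21 convert it into the N-acyloxyphthalimide F3. Under the conditions of step 15, F3 should undergo an ordinary decarboxylative Giese cyclisation (radical conjugate addition to the now unhindered enone β-carbon C8a, hydrogen transfer to C4a) to the 4a,8a-dihydro compound F4. Aerobic Pd(II) dehydrogenation of this 2,3-dihydro-4-pyranone (Pd(TFA)2, DMSO, O2, AcOH, 60 °C) restores the pyranone and gives 24.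

2. Step 8. Facial selectivity in the Grignard addition may be poor, for example through competing chelation of magnesium by the dioxolane oxygen, so that much of the C5 epimer forms. The fallback sets out from 7 and 11 and returns at 13. The 5R alcohol F5, separated from the addition mixture, is inverted at C5 by Mitsunobu reaction (4-nitrobenzoic acid, PPh3, DIAD, toluene, 0 °C) to the (5S)-4-nitrobenzoate F6. Brief methanolysis (K2CO3, MeOH, 0 °C) then gives 13.

3. Step 12. Hydroxide instead of chloride may open the dichloroepoxide, which diverts the material to the α-hydroxy acid. The fallback sets out from 16 and returns at 20, and installs chlorine in a separate substitution. The Jocic reaction is run with hydroxide as the only nucleophile (KOH, dioxane/H2O, no chloride) to give the 2-hydroxy acid F7. Trimethylsilyldiazomethane gives the methyl ester F8. Appel chlorination (PPh3, CCl4, MeCN, 50 °C) gives the 2-chloro methyl ester F9. Me3SnOH (1,2-dichloroethane, 70 °C) cleaves the ester without base-induced elimination and gives 20.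

**Further compounds**

F1 | step 15 | sulfone acid (20 with SO2Me in place of SMe) | COCOc1cc(CCc2cc(=O)c([C@H](O[Si](C)(C)C(C)(C)C)[C@H](OC3(C)C)[C@H](O3)C(Cl)C(=O)O)c(S(C)(=O)=O)o2)ccc1OC
F2 | step 15 | C8a-unsubstituted pyranone 2-chloro acid | COCOc1cc(CCc2cc(=O)c([C@H](O[Si](C)(C)C(C)(C)C)[C@H](OC3(C)C)[C@H](O3)C(Cl)C(=O)O)co2)ccc1OC
F3 | step 15 | N-acyloxyphthalimide of F2 | COCOc1cc(CCc2cc(=O)c([C@H](O[Si](C)(C)C(C)(C)C)[C@H](OC3(C)C)[C@H](O3)C(Cl)C(=O)ON4C(=O)c5ccccc5C4=O)co2)ccc1OC
F4 | step 15 | 4a,8a-dihydro derivative of 24 (ring-fusion epimers) | COCOc1cc(CCC2=CC(=O)C3C(O2)[C@H](Cl)[C@@H](OC4(C)C)[C@@H](O4)[C@H]3O[Si](C)(C)C(C)(C)C)ccc1OC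
F5 | step 8 | (5R)-alcohol, C5 epimer of 13 | COCOc1cc(CCc2cc(=O)c([C@@H](O)[C@H](OC3(C)C)[C@H](O3)CO[Si](CC)(CC)CC)c(SC)o2)ccc1OC
F6 | step 8 | (5S)-4-nitrobenzoate of 13 | COCOc1cc(CCc2cc(=O)c([C@H](OC(=O)c4ccc(cc4)[N+](=O)[O-])[C@H](OC3(C)C)[C@H](O3)CO[Si](CC)(CC)CC)c(SC)o2)ccc1OC
F7 | step 12 | 2-hydroxy acid (C8 epimers) | COCOc1cc(CCc2cc(=O)c([C@H](O[Si](C)(C)C(C)(C)C)[C@H](OC3(C)C)[C@H](O3)C(O)C(=O)O)c(SC)o2)ccc1OC
F8 | step 12 | methyl 2-hydroxy ester (C8 epimers) | COCOc1cc(CCc2cc(=O)c([C@H](O[Si](C)(C)C(C)(C)C)[C@H](OC3(C)C)[C@H](O3)C(O)C(=O)OC)c(SC)o2)ccc1OC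
F9 | step 12 | methyl 2-chloro ester (C8 epimers) | COCOc1cc(CCc2cc(=O)c([C@H](O[Si](C)(C)C(C)(C)C)[C@H](OC3(C)C)[C@H](O3)C(Cl)C(=O)OC)c(SC)o2)ccc1OC
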